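The meeting had no constants for this flask, so it worked from the readings of the earlier runs, in which target is counted together with its idle adduct.

| flask | solid substrate | partner | remark | time |
|---|---|---|---|---|
| zeta | 0.65 M | 1.04 M | run made earlier |  |
| epsilon | 0.98 M | 1.04 M | run made earlier |  |
| alpha | 1.3 M | 2.1 M | run made earlier |  |
| flask | 1.3 M | 1.04 M |  | 5.0 min |

| run | time / min | target / % | idle adduct / % |
|---|---|---|---|
| zeta | 1.00 | 1.8 | 0.2 |
| zeta | 2.00 | 3.3 | 1.1 |
| zeta | 3.00 | 7.1 | 2.6 |
| zeta | 4.00 | 9.7 | 2.6 |
| epsilon | 1.00 | 0.5 | 0 |
| epsilon | 2.00 | 2.8 | 1.0 |
| epsilon | 3.00 | 4.7 | 2.1 |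
| epsilon | 4.00 | 7.5 | 2.4 |
| alpha | 0.500 | 0 | 0 |
| alpha | 1.33 | 2.2 | 0.7 |
| alpha | 2.50 | 4.2 | 3.4 |
| alpha | 4.00 | 9.6 | 3.8 |

(each reading ± 0.5 percentage points)

* amount of target and idle adduct together at 5.0 min, in percent of the solid substrate charged
* concentration of dissolved substrate in solution at 5.0 min, in percent of saturation

- target is meant together with its idle adduct
- solid, in amounts per volume of the solution: solid substrate
- at the start none of the solid substrate is in solution
- dissolved substrate means what is dissolved; the solid is not counted in it

The first speaker compared zeta with epsilon at their last readings: the solid charge rose by a factor of 1.51, but c(target) in M rose by a factor of 1.17. She read this as an apparent reaction order of 0.374 in the solid charge, a reading that carries the scatter. The second speaker noted that alpha, with twice the partner of zeta and more solid too, held twice the c(target) of zeta. He therefore proposed dividing c(target) by the c(partner) charged and by the time. This gave 0.0152 /min for zeta, 0.0177 /min for epsilon and 0.0149 /min for alpha, readings that carry their scatter. Their mean, 0.0159 /min, is the partner yield rate g, target formed per partner charged per minute. Multiplied by the flask's c(partner) and time and divided by its solid charge, it gave him 6.36%; he offered no figure for saturation.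

The forecast disagreed, holding that “dissolution, which scales with solid, partly limits the rate”, and stood at 13% and 37% of saturation, a yield above his.

The flask gave 6.62% and 23.5% of saturation.

    solid substrate ⇌ dissolved substrate, rate k1*(cs1 - [dissolved substrate]) while solid is left; crystals form when [dissolved substrate] > cs1 (solubility = 0.990 M, k = 0.0980 /min)
    dissolved substrate + partner → target (k = 0.160 /M/min)
    partner → decomposed reagent (k = 0.130 /min)
    partner + target ⇌ idle adduct, settled at all times (K = 0.820 /M)
    2 solid substrate → homo dimer (k = 0.850 /M/min)

The flask's own g is 0.0165 /min, close to the carried 0.0159 /min. For the neighbouring flask with 0.52 M of solid substrate, g predicts 15.9%, and that flask gave 15.3%. The largest single proven effect on the flask is the low solubility of dissolved substrate, which also sets how fast it dissolves . The run of this flask without that low solubility reaches 31.8% instead of 6.62%.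

The data are calculated for substances that don't exist; scatter was added.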